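**Retrosynthetic overview** (flavanone numbering: O1, C2, C3, C4, C4a, C5–C8, C8a; ring A = benzo ring, ring B = 2-aryl ring, ring C = pyranone)
1. The quinone of ring B is taken back to a 2',4',5'-trimethoxyphenyl group (oxidative demethylation last), the 5-OH to a benzyl ether, and the C4 ketone to a carbinol.
2. Structural feature used: O1 bridges C8a of ring A and the benzylic C2, and ring A descends from a symmetric 2,6-dihydroxyacetophenone. One phenol oxygen is kept as O5 (benzyl ether), the other is turned into a C8a triflate, and O1 is supplied by the C2 carbinol. Ring C is closed at O1–C8a by intramolecular palladium-catalysed C–O coupling.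
3. C2–C3 comes from a (+)-Ipc2BCl aldol of the acetyl group with 2,4,5-trimethoxybenzaldehyde (sets C2); the ketone is then reduced to the anti carbinol.
4. The ring A block is made from 2,4,6-trihydroxyacetophenone by double C-methylation, 4-O-methylation, mono-benzylation and triflation.
5. Ring order: rings A and B are bought as arenes, ring C is the only ring formed (step 7), and ring B becomes the quinone in the last step.

Key step: step 7

Remark: the target has one stereocentre, C2, which is (S) by CIP analysis of the given SMILES; the C4 carbinol of 12 and 13 is a temporary stereocentre that is erased in step 8.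

**Step 1**
Reactants: 1 2,4,6-trihydroxyacetophenone
Product: 2 1-(2,4,6-trihydroxy-3,5-dimethylphenyl)ethanone
Conditions: NaOMe (2.2 equiv), MeI (2.1 equiv), MeOH, 0 °C to 45 °C; aq. HCl work-up
Reagents that add atoms: iodomethane, CI
Why: Nuclear C-methylation of a phloroglucinol-type phenoxide: the ambident anion of 1 is alkylated at its two free ring carbons, and limiting MeI to about two equivalents should hold back the dearomatised gem-dimethyl by-product.

**Step 2**
Reactants: 2 1-(2,4,6-trihydroxy-3,5-dimethylphenyl)ethanone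
Product: 3 1-(2,6-dihydroxy-4-methoxy-3,5-dimethylphenyl)ethanone
Conditions: Me2SO4 (1.0 equiv), K2CO3 (1.1 equiv), acetone, rt
Reagents that add atoms: dimethyl sulfate, COS(=O)(=O)OC
Why: Regioselective Williamson O-methylation: the 4-OH, para to the acetyl group, is the most acidic and is not held in the hydrogen-bonded chelate with the carbonyl oxygen, so one equivalent of Me2SO4 should react there.

**Step 3**
Reactants: 3 1-(2,6-dihydroxy-4-methoxy-3,5-dimethylphenyl)ethanone; 4 benzyl bromide
Product: 5 1-[2-(benzyloxy)-6-hydroxy-4-methoxy-3,5-dimethylphenyl]ethanone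
Conditions: 4 (1.05 equiv), K2CO3 (1.2 equiv), acetone, reflux
Reagents that add atoms: none
Why: Williamson etherification: the two phenols of 3 are equivalent by symmetry, and after the first benzylation the remaining OH is locked in a strong hydrogen bond to the acetyl oxygen, so a second benzylation should be slow.

**Step 4**
Reactants: 5 1-[2-(benzyloxy)-6-hydroxy-4-methoxy-3,5-dimethylphenyl]ethanone
Product: 6 2-acetyl-3-(benzyloxy)-5-methoxy-4,6-dimethylphenyl trifluoromethanesulfonate
Conditions: Tf2O (1.2 equiv), pyridine (3 equiv), CH2Cl2, 0 °C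
Reagents that add atoms: trifluoromethanesulfonic anhydride, O=S(=O)(OS(=O)(=O)C(F)(F)F)C(F)(F)F
Why: O-Sulfonylation of the remaining phenol gives the aryl triflate that will be the leaving group at C8a; the ketone and the ethers are inert to Tf2O/pyridine at 0 °C.

**Step 5**
Reactants: 6 2-acetyl-3-(benzyloxy)-5-methoxy-4,6-dimethylphenyl trifluoromethanesulfonate; 7 (+)-B-chlorodiisopinocampheylborane, (+)-Ipc2BCl; 8 2,4,5-trimethoxybenzaldehyde
Product: 11 3-(benzyloxy)-2-[(3S)-3-hydroxy-3-(2,4,5-trimethoxyphenyl)propanoyl]-5-methoxy-4,6-dimethylphenyl trifluoromethanesulfonate, via enol diisopinocampheylborinate 9 (not isolated), via boron aldolate 10 (not isolated)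
Conditions: 7 (1.3 equiv), Et3N (1.5 equiv), Et2O, 0 °C; then 8, −78 °C to −20 °C; then MeOH, pH 7 phosphate buffer, 30% H2O2, 0 °C
Reagents that add atoms: none
Why: Reagent-controlled boron aldol of a methyl ketone (Paterson-type Ipc2BCl aldol): enolisation at the acetyl CH3 gives 9, which should add to the si face of aldehyde 8 under control of the (+)-isopinocampheyl ligands to set the (S) carbinol (the future C2), and buffered H2O2 releases 11 from borinate 10.

**Step 6**
Reactants: 11 3-(benzyloxy)-2-[(3S)-3-hydroxy-3-(2,4,5-trimethoxyphenyl)propanoyl]-5-methoxy-4,6-dimethylphenyl trifluoromethanesulfonate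
Product: 12 3-(benzyloxy)-2-[(1S,3S)-1,3-dihydroxy-3-(2,4,5-trimethoxyphenyl)propyl]-5-methoxy-4,6-dimethylphenyl trifluoromethanesulfonate
Conditions: Me4NBH(OAc)3 (5 equiv), MeCN/AcOH (1:1), −30 °C; aq. potassium sodium tartrate (KNaC4H4O6) work-up
Reagents that add atoms: none
Why: Evans–Saksena reduction: the C2 hydroxyl exchanges onto boron and hydride is delivered intramolecularly through a chair six-membered transition state, which should give the 1,3-anti diol, that is the (S) carbinol at C4.

**Step 7**
Reactants: 12 3-(benzyloxy)-2-[(1S,3S)-1,3-dihydroxy-3-(2,4,5-trimethoxyphenyl)propyl]-5-methoxy-4,6-dimethylphenyl trifluoromethanesulfonate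
Product: 13 (2S,4S)-5-(benzyloxy)-7-methoxy-6,8-dimethyl-2-(2,4,5-trimethoxyphenyl)chroman-4-ol (2,4-cis)
Conditions: Pd(OAc)2 (5 mol %), 2-(di-tert-butylphosphino)-1,1'-binaphthyl (7.5 mol %), Cs2CO3 (1.5 equiv), toluene, 80 °C
Reagents that add atoms: none
Why: Pd(OAc)2 is reduced in the flask to a zerovalent palladium–phosphine complex that adds oxidatively into the C8a–OTf bond; carbonate then converts the C2 hydroxyl into a palladium-bound alkoxide, and C–O reductive elimination from this divalent aryl(alkoxo)palladium forms O1–C8a. The closest known reaction type is the Buchwald–Hartwig-type intramolecular etherification of aryl halides and sulfonates with secondary alcohols, which gives chromans. Ring C closes as a six-membered ring through a seven-membered oxapalladacycle, the C2–C3–C4–C4a tether holding the alkoxide next to the metal. No stereocentre is formed: neither the C2–O nor the C4–O bond is broken, so the aldol-derived (S) configuration at C2 and the (S) carbinol at C4 are carried through unchanged. The step needs arylation of the C2 hydroxyl and not the C4 hydroxyl, which is secured because closure through the C4 oxygen would give a four-membered benzoxete, and it needs reductive elimination to outrun beta-hydride elimination of the benzylic alkoxide, for which the bulky electron-rich di-tert-butylbiarylphosphine and the intramolecular setting are chosen. Cs2CO3 in toluene keeps the alkoxide concentration low so that the triflate is not cleaved at sulfur before the electron-rich, di-ortho-substituted C–OTf bond has undergone oxidative addition.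

**Step 8**
Reactants: 13 (2S,4S)-5-(benzyloxy)-7-methoxy-6,8-dimethyl-2-(2,4,5-trimethoxyphenyl)chroman-4-ol
Product: 14 (2S)-5-(benzyloxy)-7-methoxy-6,8-dimethyl-2-(2,4,5-trimethoxyphenyl)chroman-4-one
Conditions: Dess–Martin periodinane (1.3 equiv), NaHCO3 (5 equiv), CH2Cl2, 0 °C to rt
Reagents that add atoms: none
Why: Dess–Martin oxidation of the benzylic C4 carbinol to the aryl ketone under bicarbonate buffer, mild enough to leave the electron-rich ring B and the C2 stereocentre (beta to the new carbonyl) untouched.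

**Step 9**
Reactants: 14 (2S)-5-(benzyloxy)-7-methoxy-6,8-dimethyl-2-(2,4,5-trimethoxyphenyl)chroman-4-one
Product: 15 (2S)-5-hydroxy-7-methoxy-6,8-dimethyl-2-(2,4,5-trimethoxyphenyl)chroman-4-one
Conditions: H2 (1 atm), 10% Pd/C, EtOAc, rt, stopped when 14 is consumed
Reagents that add atoms: none
Why: Catalytic hydrogenolysis of the aryl benzyl ether under neutral conditions, chosen over a Lewis acid because the C2–O1 bond (benzylic to the trimethoxyphenyl ring and vinylogous to the C4 carbonyl) would ionise and racemise under acid.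

**Step 10**
Reactants: 15 (2S)-5-hydroxy-7-methoxy-6,8-dimethyl-2-(2,4,5-trimethoxyphenyl)chroman-4-one
Product: 16 2-[(2S)-5-hydroxy-7-methoxy-6,8-dimethyl-4-oxochroman-2-yl]-5-methoxycyclohexa-2,5-diene-1,4-dione (CNP0208927.1)
Conditions: (NH4)2Ce(NO3)6 (2.2 equiv), MeCN/H2O (2:1), 0 °C, short reaction time
Reagents that add atoms: water, O
Why: Oxidative demethylation with (NH4)2Ce(NO3)6: the 1,2,4-trimethoxyarene of ring B is the most easily oxidised site, its para-related 2'- and 5'-methoxy groups leave as methanol and are replaced by carbonyl oxygens from water, while the hydrogen-bonded, acyl-deactivated phenol of ring A should survive and C2 is not touched.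

**Compound list**
1 | 2,4,6-trihydroxyacetophenone | CC(=O)c1c(O)cc(O)cc1O | starting material
2 | 1-(2,4,6-trihydroxy-3,5-dimethylphenyl)ethanone | CC(=O)c1c(O)c(C)c(O)c(C)c1O | intermediate
3 | 1-(2,6-dihydroxy-4-methoxy-3,5-dimethylphenyl)ethanone | CC(=O)c1c(O)c(C)c(OC)c(C)c1O | intermediate
4 | benzyl bromide | BrCc1ccccc1 | starting material
5 | 1-[2-(benzyloxy)-6-hydroxy-4-methoxy-3,5-dimethylphenyl]ethanone | CC(=O)c1c(OCc2ccccc2)c(C)c(OC)c(C)c1O | intermediate
6 | 2-acetyl-3-(benzyloxy)-5-methoxy-4,6-dimethylphenyl trifluoromethanesulfonate | CC(=O)c1c(OCc2ccccc2)c(C)c(OC)c(C)c1OS(=O)(=O)C(F)(F)F | intermediate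
7 | (+)-B-chlorodiisopinocampheylborane, chlorobis[(1S,2R,3S,5S)-2,6,6-trimethylbicyclo[3.1.1]heptan-3-yl]borane | ClB([C@H]1C[C@H]2C[C@@H]([C@@H]1C)C2(C)C)[C@H]1C[C@H]2C[C@@H]([C@@H]1C)C2(C)C | starting material
8 | 2,4,5-trimethoxybenzaldehyde | COc1cc(OC)c(C=O)cc1OC | starting material
9 | enol diisopinocampheylborinate of 6 | C=C(OB([C@H]1C[C@H]2C[C@@H]([C@@H]1C)C2(C)C)[C@H]1C[C@H]2C[C@@H]([C@@H]1C)C2(C)C)c1c(OCc2ccccc2)c(C)c(OC)c(C)c1OS(=O)(=O)C(F)(F)F | intermediate
10 | O-(diisopinocampheylboranyl) derivative of aldol 11 (boron aldolate, S at the carbinol carbon) | COc1cc(OC)c([C@@H](OB([C@H]5C[C@H]6C[C@@H]([C@@H]5C)C6(C)C)[C@H]5C[C@H]6C[C@@H]([C@@H]5C)C6(C)C)CC(=O)c2c(OCc3ccccc3)c(C)c(OC)c(C)c2OS(=O)(=O)C(F)(F)F)cc1OC | intermediate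
11 | 3-(benzyloxy)-2-[(3S)-3-hydroxy-3-(2,4,5-trimethoxyphenyl)propanoyl]-5-methoxy-4,6-dimethylphenyl trifluoromethanesulfonate | COc1cc(OC)c([C@@H](O)CC(=O)c2c(OCc3ccccc3)c(C)c(OC)c(C)c2OS(=O)(=O)C(F)(F)F)cc1OC | intermediate
12 | 3-(benzyloxy)-2-[(1S,3S)-1,3-dihydroxy-3-(2,4,5-trimethoxyphenyl)propyl]-5-methoxy-4,6-dimethylphenyl trifluoromethanesulfonate | COc1cc(OC)c([C@@H](O)C[C@H](O)c2c(OCc3ccccc3)c(C)c(OC)c(C)c2OS(=O)(=O)C(F)(F)F)cc1OC | intermediate
13 | (2S,4S)-5-(benzyloxy)-7-methoxy-6,8-dimethyl-2-(2,4,5-trimethoxyphenyl)chroman-4-ol | COc1cc(OC)c([C@@H]2C[C@H](O)c3c(OCc4ccccc4)c(C)c(OC)c(C)c3O2)cc1OC | intermediate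
14 | (2S)-5-(benzyloxy)-7-methoxy-6,8-dimethyl-2-(2,4,5-trimethoxyphenyl)chroman-4-one | COc1cc(OC)c([C@@H]2CC(=O)c3c(OCc4ccccc4)c(C)c(OC)c(C)c3O2)cc1OC | intermediate
15 | (2S)-5-hydroxy-7-methoxy-6,8-dimethyl-2-(2,4,5-trimethoxyphenyl)chroman-4-one | COc1cc(OC)c([C@@H]2CC(=O)c3c(O)c(C)c(OC)c(C)c3O2)cc1OC | intermediate
16 | 2-[(2S)-5-hydroxy-7-methoxy-6,8-dimethyl-4-oxochroman-2-yl]-5-methoxycyclohexa-2,5-diene-1,4-dione | COC1=CC(=O)C([C@@H]2CC(=O)c3c(O)c(C)c(OC)c(C)c3O2)=CC1=O | target

**Step count**
Total: 10 steps. Longest linear sequence: 10 steps (1 to 16).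

**Steps most likely to fail**

Step 7 (key step). Oxidative addition into the electron-rich, di-ortho-substituted aryl triflate may be slow. Beta-hydride elimination of the benzylic C2 alkoxide would oxidise C2 and reduce the arene. The C4 alkoxide may take the triflyl group from the neighbouring oxygen. The fallback forms O1–C2 instead of O1–C8a, by Mitsunobu inversion, and therefore needs the enantiomeric carbinol. It sets out from 6. Aldol with (−)-Ipc2BCl, Et3N and 8 should pass through the enol borinate F1 and the boron aldolate F2 to the (R)-aldol F3. Me4NBH(OAc)3 reduction should give the (1R,3R)-diol triflate F4. Et4NOH in dioxane should cleave the triflate at sulfur to the phenol F5. PPh3 and diisopropyl azodicarboxylate in THF at 0 °C should close ring C with inversion at C2 to the (2S,4R)-flavan-4-ol F6. Dess–Martin oxidation of F6 comes back to the route at 14.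

Step 5. Enolisation and addition may be sluggish with the twisted, doubly ortho-substituted aryl methyl ketone and the electron-rich aldehyde. Facial selectivity of methyl ketone enol borinates is expected to be only moderate, so enrichment by recrystallisation of 12 is planned. Retro-aldol or dehydration may occur on work-up. The fallback sets C2 by ketone reduction and sets out from 6. LiN(SiMe3)2 (2.2 equiv, THF, −78 °C) should give the lithium enolate F7, and acylation with 2,4,5-trimethoxybenzoyl chloride the 1,3-diketone F8. Noyori asymmetric transfer hydrogenation with RuCl[(S,S)-TsDPEN](p-cymene) in HCO2H/Et3N should reduce the less hindered ring B carbonyl to the (S) carbinol. This comes back to the route at 11; any further catalyst-controlled reduction of the hindered carbonyl would lead on to 12.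

Step 9. Hydrogenolysis may go too far, cleaving the benzylic C2–O1 bond (ring opening) or reducing the C4 carbonyl. The fallback reverses the order of the last two operations and sets out from 14. (NH4)2Ce(NO3)6 in MeCN/H2O at 0 °C should give the benzyl-protected quinone F9, in which ring B is electron-poor and C2–O1 is no longer acid-labile. BCl3 with pentamethylbenzene in CH2Cl2 at −78 °C should then remove the peri-benzyl ether. This comes back to the route at 16.

**Further compounds**
F1 | step 7 | enol borinate of 6 from (−)-Ipc2BCl | C=C(OB([C@@H]1C[C@@H]2C[C@H]([C@H]1C)C2(C)C)[C@@H]1C[C@@H]2C[C@H]([C@H]1C)C2(C)C)c1c(OCc2ccccc2)c(C)c(OC)c(C)c1OS(=O)(=O)C(F)(F)F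
F2 | step 7 | boron aldolate of F3 (R at the carbinol carbon) | COc1cc(OC)c([C@H](OB([C@@H]5C[C@@H]6C[C@H]([C@H]5C)C6(C)C)[C@@H]5C[C@@H]6C[C@H]([C@H]5C)C6(C)C)CC(=O)c2c(OCc3ccccc3)c(C)c(OC)c(C)c2OS(=O)(=O)C(F)(F)F)cc1OC
F3 | step 7 | 3-(benzyloxy)-2-[(3R)-3-hydroxy-3-(2,4,5-trimethoxyphenyl)propanoyl]-5-methoxy-4,6-dimethylphenyl trifluoromethanesulfonate | COc1cc(OC)c([C@H](O)CC(=O)c2c(OCc3ccccc3)c(C)c(OC)c(C)c2OS(=O)(=O)C(F)(F)F)cc1OC
F4 | step 7 | 3-(benzyloxy)-2-[(1R,3R)-1,3-dihydroxy-3-(2,4,5-trimethoxyphenyl)propyl]-5-methoxy-4,6-dimethylphenyl trifluoromethanesulfonate | COc1cc(OC)c([C@H](O)C[C@@H](O)c2c(OCc3ccccc3)c(C)c(OC)c(C)c2OS(=O)(=O)C(F)(F)F)cc1OC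
F5 | step 7 | 3-(benzyloxy)-2-[(1R,3R)-1,3-dihydroxy-3-(2,4,5-trimethoxyphenyl)propyl]-5-methoxy-4,6-dimethylphenol | COc1cc(OC)c([C@H](O)C[C@@H](O)c2c(OCc3ccccc3)c(C)c(OC)c(C)c2O)cc1OC
F6 | step 7 | (2S,4R)-5-(benzyloxy)-7-methoxy-6,8-dimethyl-2-(2,4,5-trimethoxyphenyl)chroman-4-ol | COc1cc(OC)c([C@@H]2C[C@@H](O)c3c(OCc4ccccc4)c(C)c(OC)c(C)c3O2)cc1OC
F7 | step 5 | lithium enolate of 6 | [Li]OC(=C)c1c(OCc2ccccc2)c(C)c(OC)c(C)c1OS(=O)(=O)C(F)(F)F
F8 | step 5 | 3-(benzyloxy)-5-methoxy-4,6-dimethyl-2-[3-oxo-3-(2,4,5-trimethoxyphenyl)propanoyl]phenyl trifluoromethanesulfonate | COc1cc(OC)c(C(=O)CC(=O)c2c(OCc3ccccc3)c(C)c(OC)c(C)c2OS(=O)(=O)C(F)(F)F)cc1OC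
F9 | step 9 | 2-[(2S)-5-(benzyloxy)-7-methoxy-6,8-dimethyl-4-oxochroman-2-yl]-5-methoxycyclohexa-2,5-diene-1,4-dione | COC1=CC(=O)C([C@@H]2CC(=O)c3c(OCc4ccccc4)c(C)c(OC)c(C)c3O2)=CC1=O
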